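**Plan**

1. Cuts (chromene numbering O1 to C8a, pyrone atoms primed): the CH2–C3' bond of the methylene bridge; both C–C bonds of the C8 ketone, C8–C(=O) and C(=O)–CH(CH3)CH2CH3; C6–CHO and C8–I back to ring C–H bonds; O1–C2 and C4–C4a of the pyran ring; the pyrone into pentan-3-one and a malonyl unit.
2. Enabling feature: the ketone carbonyl carbon lies between aromatic C8, which is walled in by the C7 oxygen and by O1 of the pyran ring, and an easily epimerised sec-butyl methine. Because that one carbon can be delivered as CO, both of its C–C bonds can be forged at palladium in a medium free of acid and base.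
3. Forward order: the pyran ring is fused onto the phloroglucinol benzene ring, C6 is formylated and C8 iodinated by two successive directed metalations, and the three-component ketone synthesis follows. The separately made pyrone ring is then attached through the aldehyde by reductive alkylation, and the two acetals are removed last.
4. Stereochemistry: the single stereocentre stems from (R)-butan-2-ol. It is inverted once when a stannyl anion displaces the mesylate (R to S) and then passes from tin to the acyl-palladium species with retention. It becomes alpha to a carbonyl group only in the key step.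

Key step: step 7

Assumption: 5-chloro-1-aza-5-stannabicyclo[3.3.3]undecane and enantiopure (R)-butan-2-ol are taken as purchasable reagents.

**Step 1**
Reactants: 1 phloroglucinol; 2 3-methylbut-2-enal
Product: 4 2,2-dimethyl-2H-chromene-5,7-diol, via o-quinone methide 3 (not isolated)
Conditions: 1 (2 equiv), ethylenediammonium diacetate (10 mol %), DMF, 100 °C
Reagents that add atoms: none
Why: An amine-salt-catalysed Knoevenagel-type condensation at a ring carbon of 1 should give the o-quinone methide 3, which closes the pyran ring by oxa-6π electrocyclisation (the formal [3+3] chromene annulation of resorcinols with enals); the threefold symmetry of 1 allows only one mono-adduct and the excess of 1 holds back a second annulation.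

**Step 2**
Reactants: 4 2,2-dimethyl-2H-chromene-5,7-diol
Product: 5 5,7-bis(methoxymethoxy)-2,2-dimethyl-2H-chromene
Conditions: NaH, MOMCl, DMF, 0 °C to rt
Reagents that add atoms: chloromethyl methyl ether (MOMCl), COCCl
Why: Williamson-type O-alkylation of both phenoxides with the hard electrophile MOMCl should give acetals that survive organolithium reagents, palladium and amine catalysis, steer the coming metalations and fall off under mild acid.

**Step 3**
Reactants: 5 5,7-bis(methoxymethoxy)-2,2-dimethyl-2H-chromene
Product: 8 5,7-bis(methoxymethoxy)-2,2-dimethyl-2H-chromene-6-carbaldehyde, via 6-lithiochromene 6 (not isolated), via lithium hemiaminal alkoxide 7 (not isolated)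
Conditions: n-BuLi, THF, 0 °C; DMF, 0 °C to rt; H2O
Reagents that add atoms: N,N-dimethylformamide (DMF), CN(C)C=O
Why: In this directed ortho-metalation C6–H lies between two methoxymethoxy groups that can each fold their outer oxygen onto lithium, whereas C8–H has only one such arm beside the non-chelating O1, so deprotonation should take place at C6 and DMF then delivers the formyl group.

**Step 4**
Reactants: 8 5,7-bis(methoxymethoxy)-2,2-dimethyl-2H-chromene-6-carbaldehyde
Product: 12 8-iodo-5,7-bis(methoxymethoxy)-2,2-dimethyl-2H-chromene-6-carbaldehyde, via amino alkoxide 9 (not isolated), via 8-lithio amino alkoxide 10 (not isolated), via 8-iodo amino alkoxide 11 (not isolated)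
Conditions: Me2NCH2CH2NHMe, n-BuLi, THF, −20 °C, then 8; n-BuLi, −20 to 0 °C; I2, −78 °C; H2O
Reagents that add atoms: iodine, [I][I]
Why: In situ protection of the aldehyde as an α-amino alkoxide makes it inert to n-BuLi, directed ortho-metalation then removes the only remaining ring proton (C8–H, between the C7 acetal oxygen and O1), and the aryllithium consumes iodine at −78 °C far faster than the electron-rich C3=C4 bond could, which an electrophilic aromatic iodination would put at risk.

**Step 5**
Reactants: 13 (R)-butan-2-ol
Product: 14 (R)-butan-2-yl methanesulfonate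
Conditions: MsCl, Et3N, CH2Cl2, 0 °C
Reagents that add atoms: methanesulfonyl chloride (MsCl), CS(=O)(=O)Cl
Why: Sulfonylation takes place at oxygen and leaves the C–O bond, and hence the R configuration, untouched.

**Step 6**
Reactants: 15 5-chloro-1-aza-5-stannabicyclo[3.3.3]undecane; 14 (R)-butan-2-yl methanesulfonate
Product: 17 5-[(S)-butan-2-yl]-1-aza-5-stannabicyclo[3.3.3]undecane, via stannatranyllithium 16 (not isolated)
Conditions: 15, Li, naphthalene (10 mol %), THF, 0 °C to rt; then 14, −78 °C to rt
Reagents that add atoms: none
Why: Reductive lithiation of the Sn–Cl bond should give a soft stannyl anion that displaces the secondary sulfonate by SN2 with inversion (R to S), a sulfonate being chosen because it avoids the electron-transfer pathway that erodes configuration with secondary halides.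

**Step 7**
Reactants: 12 8-iodo-5,7-bis(methoxymethoxy)-2,2-dimethyl-2H-chromene-6-carbaldehyde; 18 carbon monoxide; 17 5-[(S)-butan-2-yl]-1-aza-5-stannabicyclo[3.3.3]undecane
Product: 19 5,7-bis(methoxymethoxy)-2,2-dimethyl-8-[(S)-2-methylbutanoyl]-2H-chromene-6-carbaldehyde
Conditions: Pd(dba)2 (5 mol %), JackiePhos (2-{bis[3,5-bis(trifluoromethyl)phenyl]phosphino}-3,6-dimethoxy-2',4',6'-triisopropylbiphenyl, 10 mol %), CuCl (1.5 equiv), CO (5 bar), MeCN, 60 °C
Reagents that add atoms: none
Why: Proposed new method: zerovalent palladium should add oxidatively into the C8–I bond of 12, the resulting aryl-palladium species, squeezed between the C7 acetal oxygen and O1, should take up CO by migratory insertion, the aroyl-palladium halide should then accept the sec-butyl group of 17, and acyl–alkyl reductive elimination should release 19, so that C8–C(=O) and C(=O)–Cα are both made in one flask. The closest known reaction types are the carbonylative Stille coupling of aryl iodides with simple stannanes and the stereoretentive palladium-catalysed arylation and acylation of enantioenriched secondary alkyl azastannatranes, whose catalyst system (electron-poor bulky biaryl phosphine plus CuCl) is taken over here; their merger into a three-component reaction is the untested part. No ring is closed. The Cα stereocentre is controlled by the reagent alone: transannular N-to-Sn donation weakens the apical Sn–C(sec-butyl) bond so that only this group leaves tin, and it should do so through a closed, halide-bridged transition state with retention, which turns (S)-17 into (S)-19. Two selectivities are needed, CO insertion ahead of transmetalation (otherwise the 8-sec-butyl arene forms) and reductive elimination ahead of β-hydride elimination; the first is secured by the two ortho oxygen substituents at C8, which slow transmetalation at the aryl stage and make the less congested aroyl complex the resting point, together with the CO pressure, and the second by the π-acidic phosphine and the acyl ligand. As neither base nor acid is present, the new α-stereocentre is not enolised and the C6 aldehyde, the acetals and the C3=C4 bond remain spectators.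

**Step 8**
Reactants: 20 pentan-3-one
Product: 21 (Z)-trimethyl(pent-2-en-3-yloxy)silane
Conditions: TMSOTf, Et3N, CH2Cl2, 0 °C
Reagents that add atoms: trimethylsilyl trifluoromethanesulfonate (TMSOTf), C[Si](C)(C)OS(=O)(=O)C(F)(F)F
Why: Soft enolisation of the symmetrical ketone with a silyl triflate and a tertiary amine can give only one constitutional enol silane, and its double-bond geometry (mainly Z) is lost in the next step.

**Step 9**
Reactants: 21 (Z)-trimethyl(pent-2-en-3-yloxy)silane; 22 malonyl dichloride
Product: 24 6-ethyl-4-hydroxy-5-methyl-2H-pyran-2-one, via tricarbonyl chloride 23 (not isolated)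
Conditions: Et2O, −78 °C to rt
Reagents that add atoms: none
Why: C-acylation of the enol silane by one acyl chloride function should give 23, whose enol oxygen closes onto the second acyl chloride, which is the known 4-hydroxy-2-pyrone synthesis from silyl enol ethers and malonyl dichloride.

**Step 10**
Reactants: 19 5,7-bis(methoxymethoxy)-2,2-dimethyl-8-[(S)-2-methylbutanoyl]-2H-chromene-6-carbaldehyde; 24 6-ethyl-4-hydroxy-5-methyl-2H-pyran-2-one
Product: 26 3-({5,7-bis(methoxymethoxy)-2,2-dimethyl-8-[(S)-2-methylbutanoyl]-2H-chromen-6-yl}methyl)-6-ethyl-4-hydroxy-5-methyl-2H-pyran-2-one, via Knoevenagel adduct 25 (not isolated)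
Conditions: diethyl 2,6-dimethyl-1,4-dihydropyridine-3,5-dicarboxylate (Hantzsch ester, 1.2 equiv), L-proline (20 mol %), CH2Cl2/EtOH, rt
Reagents that add atoms: none
Why: In this organocatalytic three-component reductive alkylation, Knoevenagel condensation of the C6 aldehyde with the nucleophilic C3' of 24 should give 25, a strong hydride acceptor that the Hantzsch ester reduces by conjugate hydride transfer before a second pyrone can add, while the shielded C8 ketone, its α-stereocentre and the C3=C4 bond are not addressed.

**Step 11**
Reactants: 26 3-({5,7-bis(methoxymethoxy)-2,2-dimethyl-8-[(S)-2-methylbutanoyl]-2H-chromen-6-yl}methyl)-6-ethyl-4-hydroxy-5-methyl-2H-pyran-2-one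
Product: 27 3-({5,7-dihydroxy-2,2-dimethyl-8-[(S)-2-methylbutanoyl]-2H-chromen-6-yl}methyl)-6-ethyl-4-hydroxy-5-methyl-2H-pyran-2-one
Conditions: HCl (0.5 M in MeOH), rt
Reagents that add atoms: none
Why: Acid-catalysed acetal exchange with methanol should remove both phenolic methoxymethyl groups at room temperature, where the 2,2-dimethylchromene, the methylene bridge and the α-branched, slowly enolising ketone are expected to persist.

**Compound list**

1 | phloroglucinol (benzene-1,3,5-triol) | Oc1cc(O)cc(O)c1 | starting material
2 | 3-methylbut-2-enal | CC(C)=CC=O | starting material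
3 | 3,5-dihydroxy-6-(3-methylbut-2-en-1-ylidene)cyclohexa-2,4-dien-1-one (o-quinone methide, formed in situ, exocyclic geometry undefined) | O=C1C=C(O)C=C(O)C1=CC=C(C)C | intermediate
4 | 2,2-dimethyl-2H-chromene-5,7-diol | Oc1cc(O)c2C=CC(C)(C)Oc2c1 | intermediate
5 | 5,7-bis(methoxymethoxy)-2,2-dimethyl-2H-chromene | COCOc1cc(OCOC)c2C=CC(C)(C)Oc2c1 | intermediate
6 | [5,7-bis(methoxymethoxy)-2,2-dimethyl-2H-chromen-6-yl]lithium (formed in situ) | COCOc1cc2OC(C)(C)C=Cc2c(OCOC)c1[Li] | intermediate
7 | lithium [5,7-bis(methoxymethoxy)-2,2-dimethyl-2H-chromen-6-yl](dimethylamino)methanolate (formed in situ, carbinol carbon undefined) | COCOc1cc2OC(C)(C)C=Cc2c(OCOC)c1C(O[Li])N(C)C | intermediate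
8 | 5,7-bis(methoxymethoxy)-2,2-dimethyl-2H-chromene-6-carbaldehyde | COCOc1cc2OC(C)(C)C=Cc2c(OCOC)c1C=O | intermediate
9 | lithium [5,7-bis(methoxymethoxy)-2,2-dimethyl-2H-chromen-6-yl]{[2-(dimethylamino)ethyl](methyl)amino}methanolate (formed in situ, carbinol carbon undefined) | COCOc1cc2OC(C)(C)C=Cc2c(OCOC)c1C(O[Li])N(C)CCN(C)C | intermediate
10 | 8-lithio derivative of 9 (formed in situ) | COCOc1c([Li])c2OC(C)(C)C=Cc2c(OCOC)c1C(O[Li])N(C)CCN(C)C | intermediate
11 | 8-iodo derivative of 9 (formed in situ) | COCOc1c(C(O[Li])N(C)CCN(C)C)c(OCOC)c2C=CC(C)(C)Oc2c1I | intermediate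
12 | 8-iodo-5,7-bis(methoxymethoxy)-2,2-dimethyl-2H-chromene-6-carbaldehyde | COCOc1c(C=O)c(OCOC)c2C=CC(C)(C)Oc2c1I | intermediate
13 | (R)-butan-2-ol | CC[C@@H](C)O | starting material
14 | (R)-butan-2-yl methanesulfonate | CC[C@@H](C)OS(C)(=O)=O | intermediate
15 | 5-chloro-1-aza-5-stannabicyclo[3.3.3]undecane | Cl[Sn]12CCCN(CCC1)CCC2 | starting material
16 | (1-aza-5-stannabicyclo[3.3.3]undecan-5-yl)lithium (formed in situ) | [Li][Sn]12CCCN(CCC1)CCC2 | intermediate
17 | 5-[(S)-butan-2-yl]-1-aza-5-stannabicyclo[3.3.3]undecane | N1(CCC2)CCC[Sn]2(CCC1)[C@@H](C)CC | intermediate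
18 | carbon monoxide | [C-]#[O+] | starting material
19 | 5,7-bis(methoxymethoxy)-2,2-dimethyl-8-[(S)-2-methylbutanoyl]-2H-chromene-6-carbaldehyde | COCOc1c(C=O)c(OCOC)c2C=CC(C)(C)Oc2c1C(=O)[C@@H](C)CC | intermediate
20 | pentan-3-one | CCC(=O)CC | starting material
21 | (Z)-trimethyl(pent-2-en-3-yloxy)silane | C/C=C(\O[Si](C)(C)C)CC | intermediate
22 | malonyl dichloride (propanedioyl dichloride) | O=C(Cl)CC(=O)Cl | starting material
23 | 4-methyl-3,5-dioxoheptanoyl chloride (formed in situ, racemic at C4) | CCC(=O)C(C)C(=O)CC(=O)Cl | intermediate
24 | 6-ethyl-4-hydroxy-5-methyl-2H-pyran-2-one | CCc1oc(=O)cc(O)c1C | intermediate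
25 | 3-({5,7-bis(methoxymethoxy)-2,2-dimethyl-8-[(S)-2-methylbutanoyl]-2H-chromen-6-yl}methylidene)-6-ethyl-5-methyl-2H-pyran-2,4(3H)-dione (formed in situ, alkene geometry undefined) | CCC1=C(C)C(=O)C(=Cc2c(OCOC)c3c(c(C(=O)[C@@H](C)CC)c2OCOC)OC(C)(C)C=C3)C(=O)O1 | intermediate
26 | 3-({5,7-bis(methoxymethoxy)-2,2-dimethyl-8-[(S)-2-methylbutanoyl]-2H-chromen-6-yl}methyl)-6-ethyl-4-hydroxy-5-methyl-2H-pyran-2-one | CCc1oc(=O)c(Cc2c(OCOC)c3c(c(C(=O)[C@@H](C)CC)c2OCOC)OC(C)(C)C=C3)c(O)c1C | intermediate
27 | 3-({5,7-dihydroxy-2,2-dimethyl-8-[(S)-2-methylbutanoyl]-2H-chromen-6-yl}methyl)-6-ethyl-4-hydroxy-5-methyl-2H-pyran-2-one (CNP0212387.1) | CCc1oc(=O)c(Cc2c(O)c3c(c(C(=O)[C@@H](C)CC)c2O)OC(C)(C)C=C3)c(O)c1C | target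

**Step count**

- Total step count: 11.
- Longest linear sequence: 7 steps (1, 2, 3, 4, 7, 10, 11).

**Steps most likely to fail**

1. Step 7.
   - What may go wrong: the sec-butyl group may be transferred at the aryl-palladium stage before CO is taken up. The electron-poor catalyst may be saturated by CO and lost as metal. β-Hydride elimination may occur from the acyl(sec-butyl)palladium intermediate. An open transmetalation may erode the configuration.
   - Fallback: the two bonds at the carbonyl carbon are made one after the other by known reactions. It sets out from 12. Palladium-catalysed hydroxycarbonylation (PdCl2(PPh3)2, CO 1 bar, H2O, Et3N, DMF, 70 °C) should give 6-formyl-5,7-bis(methoxymethoxy)-2,2-dimethyl-2H-chromene-8-carboxylic acid F1. Treatment with 1-chloro-N,N,2-trimethylprop-1-en-1-amine (CH2Cl2, 0 °C) should convert it under neutral, acetal-sparing conditions into 6-formyl-5,7-bis(methoxymethoxy)-2,2-dimethyl-2H-chromene-8-carbonyl chloride F2. The established stereoretentive palladium-catalysed acylation of secondary alkyl azastannatranes (17, Pd(dba)2, JackiePhos, CuCl, MeCN, 60 °C) then comes back to the route at 19.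

2. Step 10.
   - What may go wrong: condensation may be sluggish at an aldehyde flanked by two acetal groups. The Knoevenagel step may reverse. Hydride transfer to a donor-stabilised alkylidene may be slow. A second pyrone may add.
   - Fallback: carbonyl condensation is replaced by benzylic cation chemistry. It sets out from 19. Chemoselective reduction of the aldehyde (NaBH4, THF/MeOH, −20 °C; the ketone is shielded by two ortho substituents and its α-branch) should give (S)-1-[6-(hydroxymethyl)-5,7-bis(methoxymethoxy)-2,2-dimethyl-2H-chromen-8-yl]-2-methylbutan-1-one F3. Ionisation of this very electron-rich benzylic alcohol with catalytic Bi(OTf)3 in CH2Cl2 in the presence of 24 should alkylate C3' of the pyrone (dehydrative Friedel–Crafts-type benzylation of 4-hydroxy-2-pyrones). This comes back to the route at 26. Partial loss of an acetal on the way would do no harm, since step 11 removes both.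

3. Step 3.
   - What may go wrong: competing deprotonation at C8–H, whose lithio species is also flanked by two oxygens, would place the formyl group on the wrong ring carbon and exchange the roles of C6 and C8.
   - Fallback: the constitution is fixed by symmetry instead of by metalation. It sets out from 1. Vilsmeier–Haack formylation (POCl3, DMF, EtOAc, rt, then H2O) should give 2,4,6-trihydroxybenzaldehyde F4. Alkylation of its most acidic, non-chelated para hydroxyl with 3-chloro-3-methylbut-1-yne (K2CO3, KI, CuI cat., acetone, reflux) should give 2,6-dihydroxy-4-[(2-methylbut-3-yn-2-yl)oxy]benzaldehyde F5. Heating (xylene, 140 °C) should trigger the aromatic propargyl Claisen rearrangement, 1,5-hydrogen shift and oxa-6π closure at either of the two equivalent ortho carbons, giving only 5,7-dihydroxy-2,2-dimethyl-2H-chromene-6-carbaldehyde F6. Double protection (NaH, MOMCl, DMF) comes back to the route at 8.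

**Further compounds**

F1 | step 7 | 6-formyl-5,7-bis(methoxymethoxy)-2,2-dimethyl-2H-chromene-8-carboxylic acid | COCOc1c(C=O)c(OCOC)c2C=CC(C)(C)Oc2c1C(=O)O
F2 | step 7 | 6-formyl-5,7-bis(methoxymethoxy)-2,2-dimethyl-2H-chromene-8-carbonyl chloride | COCOc1c(C=O)c(OCOC)c2C=CC(C)(C)Oc2c1C(=O)Cl
F3 | step 10 | (S)-1-[6-(hydroxymethyl)-5,7-bis(methoxymethoxy)-2,2-dimethyl-2H-chromen-8-yl]-2-methylbutan-1-one | COCOc1c(CO)c(OCOC)c2C=CC(C)(C)Oc2c1C(=O)[C@@H](C)CC
F4 | step 3 | 2,4,6-trihydroxybenzaldehyde | O=Cc1c(O)cc(O)cc1O
F5 | step 3 | 2,6-dihydroxy-4-[(2-methylbut-3-yn-2-yl)oxy]benzaldehyde | C#CC(C)(C)Oc1cc(O)c(C=O)c(O)c1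
F6 | step 3 | 5,7-dihydroxy-2,2-dimethyl-2H-chromene-6-carbaldehyde | CC1(C)C=Cc2c(O)c(C=O)c(O)cc2O1
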